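**Plan**

1. Ring labels: A is the hydroquinone-type ring (OH para to the ether O, bridge ortho to it), B the catechol-type ring, C the para-disubstituted ring, D the meta-disubstituted ring. The retrosynthesis cuts, in order: the two O–CH3 bonds masking the phenols; the bond from C3 of ring D to the CH2 of the C/D ethano bridge, which opens the 18-membered ring; the bond from ring B to the CH2 of the A/B bridge; and the two diaryl ether C–O bonds.
2. Forward: two diaryl ether halves are made. The D–O–A half (SNAr, then methylenation) carries Br on ring D and a vinyl group on ring A. The B–O–C half (Chan–Lam) carries I on ring B and a vinyl group on ring C.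
3. The halves are joined at the A/B bridge by hydroboration/B-alkyl Suzuki coupling at the iodide. The same reaction, now intramolecular at the ring D bromide, closes the macrocycle, and BBr3 frees the phenols.
4. Enabling feature: both bridges are Ar–CH2CH2–Ar' units, so each maps onto a styrene (rings A and C) plus a halogenated aryl carbon. The ring D carbon is meta to the ether oxygen with H on both neighbours, and the two ether oxygens act as hinges, so the saturated bridge and the 18-membered ring can arise in one event with no later redox adjustment.
5. Stereochemistry: the target has no stereocentre and no stereogenic double bond, so nothing has to be set.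

Key step: step 5

Remark: compounds 1, 2, 5 and 6 are taken as catalogue compounds; both phenols are carried as methyl ethers until the last step.

**Route**

Step 1
Reactants: 1 2-fluoro-5-methoxybenzaldehyde; 2 3-bromophenol
Product: 3 2-(3-bromophenoxy)-5-methoxybenzaldehyde
Conditions: K2CO3 (2 equiv), DMAc, 140 °C
Reagents that add atoms: none
Why: Nucleophilic aromatic substitution (SNAr): the ortho formyl group stabilises the Meisenheimer adduct at the C–F carbon and fluoride is the best leaving group for this addition-controlled process, while the aryl bromide of 2 is inert to carbonate.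

Step 2
Reactants: 3 2-(3-bromophenoxy)-5-methoxybenzaldehyde
Product: 4 1-(3-bromophenoxy)-4-methoxy-2-vinylbenzene
Conditions: Ph3PCH3Br, KOtBu, THF, 0 °C → rt
Reagents that add atoms: methyltriphenylphosphonium bromide, C[P+](c1ccccc1)(c1ccccc1)c1ccccc1.[Br-]
Why: Wittig methylenation of a non-enolisable aryl aldehyde with the unstabilised ylide is reliable, and KOtBu as base avoids halogen–metal exchange at the aryl bromide.

Step 3
Reactants: 5 5-iodo-2-methoxyphenol; 6 4-vinylphenylboronic acid (2 equiv)
Product: 7 4-iodo-1-methoxy-2-(4-vinylphenoxy)benzene
Conditions: Cu(OAc)2 (1.5 equiv), pyridine, 4 Å MS, CH2Cl2, air, rt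
Reagents that add atoms: none
Why: Chan–Lam oxidative C–O coupling runs at room temperature through an aryl copper(III) phenoxide, conditions under which the aryl iodide and the styrene should stay untouched.

Step 4
Reactants: 4 1-(3-bromophenoxy)-4-methoxy-2-vinylbenzene; 7 4-iodo-1-methoxy-2-(4-vinylphenoxy)benzene
Product: 9 1-(3-bromophenoxy)-4-methoxy-2-{2-[4-methoxy-3-(4-vinylphenoxy)phenyl]ethyl}benzene, via primary alkyl-9-BBN borane 8 (not isolated)
Conditions: 9-BBN (1.1 equiv), THF, 0 °C → rt; aq K3PO4; then 7, Pd(dppf)Cl2·CH2Cl2 (5 mol %), DMF, rt
Reagents that add atoms: none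
Why: 9-BBN should add anti-Markovnikov to the styrene of 4, and the B-alkyl Suzuki–Miyaura coupling at room temperature should engage the aryl iodide of 7 much faster than the aryl bromide carried by 8, residual B–H being destroyed by the aqueous base before the vinyl group of 7 is introduced.

Step 5
Reactants: 9 1-(3-bromophenoxy)-4-methoxy-2-{2-[4-methoxy-3-(4-vinylphenoxy)phenyl]ethyl}benzene
Product: 11 di-O-methyl dihydroptychantol A (the 18-membered macrocycle of the target carrying OMe on rings A and B), via primary alkyl-9-BBN borane 10 (not isolated)
Conditions: 9-BBN (2 equiv), THF, rt; then syringe-pump addition to Pd(dppf)Cl2·CH2Cl2 (20 mol %), AsPh3 (20 mol %), Cs2CO3 (3 equiv), DMF/THF/H2O, 60 °C, final 2 mM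
Reagents that add atoms: none
Why: 9-BBN adds to the ring C vinyl group with boron on the terminal carbon; base converts the borane into a borate, Pd(0) inserts into the ring D C–Br bond, the primary alkyl group passes from boron to palladium to give a 19-membered palladacycle, and reductive elimination forms the CH2–C3(ring D) bond. The closest known reaction type is the intramolecular B-alkyl Suzuki–Miyaura macrocyclisation of ω-alkenyl aryl or vinyl halides used for cyclophanes and macrocyclic natural products. The single ring formed is the 18-membered macrocycle, closed end to end by C(sp3)–C(sp2) reductive elimination, and the new bridge arrives directly at the saturated level, so no rigid stilbene has to be accommodated in the ring. No stereocentre is created. The step needs terminal regioselectivity in the hydroboration, which the steric demand of 9-BBN on a styrene should secure, and ring closure in preference to oligomerisation and β-hydride elimination, which slow addition into a dilute catalyst solution, the large-bite-angle dppf ligand and the unhindered bromide (H on both neighbouring carbons of ring D) should secure. The methyl ethers, the diaryl ethers and the existing ethano bridge are inert, and excess B–H is destroyed by the aqueous medium.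

Step 6
Reactants: 11 di-O-methyl dihydroptychantol A
Product: 12 dihydroptychantol A
Conditions: BBr3 (6 equiv), CH2Cl2, −78 °C → rt; then H2O
Reagents that add atoms: none
Why: Lewis-acid ether cleavage with BBr3 proceeds by bromide attack on the O-methyl carbon of the boron-complexed ether, a pathway closed to the diaryl ether oxygens, so only the two methoxy groups should be unmasked.

**Compound list**

1 | 2-fluoro-5-methoxybenzaldehyde | COc1ccc(F)c(C=O)c1 | starting material
2 | 3-bromophenol | Oc1cccc(Br)c1 | starting material
3 | 2-(3-bromophenoxy)-5-methoxybenzaldehyde | COc1ccc(Oc2cccc(Br)c2)c(C=O)c1 | intermediate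
4 | 1-(3-bromophenoxy)-4-methoxy-2-vinylbenzene | COc1ccc(Oc2cccc(Br)c2)c(C=C)c1 | intermediate
5 | 5-iodo-2-methoxyphenol | COc1ccc(I)cc1O | starting material
6 | 4-vinylphenylboronic acid | OB(O)c1ccc(C=C)cc1 | starting material
7 | 4-iodo-1-methoxy-2-(4-vinylphenoxy)benzene | COc1ccc(I)cc1Oc1ccc(C=C)cc1 | intermediate
8 | 9-{2-[2-(3-bromophenoxy)-5-methoxyphenyl]ethyl}-9-borabicyclo[3.3.1]nonane (not isolated) | COc1ccc(Oc2cccc(Br)c2)c(CCB2C3CCCC2CCC3)c1 | intermediate
9 | 1-(3-bromophenoxy)-4-methoxy-2-{2-[4-methoxy-3-(4-vinylphenoxy)phenyl]ethyl}benzene | COc1ccc(Oc2cccc(Br)c2)c(CCc2ccc(OC)c(Oc3ccc(C=C)cc3)c2)c1 | intermediate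
10 | 9-{2-[4-(5-{2-[2-(3-bromophenoxy)-5-methoxyphenyl]ethyl}-2-methoxyphenoxy)phenyl]ethyl}-9-borabicyclo[3.3.1]nonane (not isolated) | COc1ccc(Oc2cccc(Br)c2)c(CCc2ccc(OC)c(Oc3ccc(CCB4C5CCCC4CCC5)cc3)c2)c1 | intermediate
11 | di-O-methyl dihydroptychantol A (18-membered macrocycle, OMe on rings A and B) | COc1ccc2c(c1)CCc1ccc(OC)c(c1)Oc1ccc(cc1)CCc1cccc(c1)O2 | intermediate
12 | dihydroptychantol A | Oc1ccc2c(c1)CCc1ccc(O)c(c1)Oc1ccc(cc1)CCc1cccc(c1)O2 | target

**Summary**

Total step count: 6. Longest linear sequence: 5 (steps 1, 2, 4, 5, 6); step 3 builds the second half in parallel.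

Steps most likely to fail:

Step 5. Intermolecular coupling may outrun ring closure and give oligomers, or the alkyl group may be lost by β-hydride elimination or protodeboronation before it is transferred within the large ring. The fallback sets out from 9 and closes the ring without any organoboron species. An intramolecular Mizoroki–Heck reaction of the ring D bromide onto the ring C vinyl group (Pd(OAc)2, P(o-tol)3, K2CO3, Bu4NBr, DMF, 110 °C, 2 mM) should give the macrocyclic (E)-stilbene analogue of 11, F1. Hydrogenation of its only C=C bond (H2, Pd/C, EtOAc) should then return to the route at 11.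

Step 4. Selectivity for the iodide over the bromide in oxidative addition may erode, so that 8 couples through its own bromide, or boron may be transferred to the vinyl group of 7. The fallback sets out from 7 and keeps the aryl bromide out of the palladium step altogether. Commercial 2-hydroxy-5-methoxybenzaldehyde is methylenated (Ph3PCH3Br, KOtBu, 2.5 equiv each, THF) to 4-methoxy-2-vinylphenol F2. Treatment with 9-BBN (2.2 equiv, the first equivalent being consumed by the phenol) should give the O,C-bis(9-BBN) derivative of F2, F3, which is not isolated. Aqueous K3PO4, then 7 and Pd(dppf)Cl2 at room temperature, should give 4-methoxy-2-{2-[4-methoxy-3-(4-vinylphenoxy)phenyl]ethyl}phenol F4. Chan–Lam arylation of this phenol with 3-bromophenylboronic acid (Cu(OAc)2, pyridine, 4 Å MS, CH2Cl2, air) attaches ring D last and returns to the route at 9.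

Step 3. Aryl transfer from copper may be slow, with protodeboronation and oxidative homocoupling of 6 or copper-promoted polymerisation of the styrene consuming the boronic acid and leaving 5 unconverted. The fallback sets out from 5 and builds the ether by SNAr. Reaction with 4-fluorobenzaldehyde (K2CO3, DMF, 120 °C) should give 4-(5-iodo-2-methoxyphenoxy)benzaldehyde F5, and Wittig methylenation (Ph3PCH3Br, KOtBu, THF, 0 °C → rt) then returns to the route at 7.

**Further compounds**

F1 | step 5 | (E)-stilbene analogue of 11 (ring C–CH=CH–ring D in place of the C/D ethano bridge) | COc1ccc2c(c1)CCc1ccc(OC)c(c1)Oc1ccc(cc1)/C=C/c1cccc(c1)O2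
F2 | step 4 | 4-methoxy-2-vinylphenol | COc1ccc(O)c(C=C)c1
F3 | step 4 | 9-{2-[2-(9-borabicyclo[3.3.1]nonan-9-yloxy)-5-methoxyphenyl]ethyl}-9-borabicyclo[3.3.1]nonane (not isolated) | COc1ccc(OB2C3CCCC2CCC3)c(CCB2C3CCCC2CCC3)c1
F4 | step 4 | 4-methoxy-2-{2-[4-methoxy-3-(4-vinylphenoxy)phenyl]ethyl}phenol | COc1ccc(O)c(CCc2ccc(OC)c(Oc3ccc(C=C)cc3)c2)c1
F5 | step 3 | 4-(5-iodo-2-methoxyphenoxy)benzaldehyde | COc1ccc(I)cc1Oc1ccc(C=O)cc1
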